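## The problem

The target is isofraxidin (7-hydroxy-6,8-dimethoxycoumarin) alkylated on O7 by C7, the neopentyl CH2 of a ring-A-seco, methyl-shifted drimane whose only carbocycle is the cyclohexane C1–C6. That ring carries three contiguous stereocentres, all R: the quaternary C1 (CH3 and C7H2OAr), C2 (3-hydroxypropyl) and C6 (CH3). The C1 methyl is trans to the C6 methyl and cis to the C2 chain, so in the chair the chain and C7 are trans-diaxial and both methyls equatorial. C2 is flanked by C3, which carries the exocyclic, tetrasubstituted C3=C8 isopropylidene; this alkene is not reliably made by olefination of a hindered, epimerisable ketone, it drifts into the ring or to isopropenyl under acid, and C2 cannot be corrected by epimerisation once set. Only C6 can reasonably come from outside: it must control C1 in an enolate alkylation, where the order of the two electrophiles decides the outcome, and C1 with C6 must then control C2. The O7–C7 bond lies on a neopentyl carbon, so SN2 chemistry there is slow, and the coumarin (unsaturated lactone, Michael acceptor) does not survive enolates, hydrides or organometallic reagents, which forces the ether to the end and the chain hydroxyl to stay masked until then. The feature that opens the route is the allyl triad C2–C3=C8 set in a p-menthane frame: C1–C6 with the C6 methyl and the C3=C8(CH3)2 unit are, carbon for carbon, (R)-pulegone with C2 as carbonyl carbon and C1 as α' carbon, and the double bond can be parked in the ring (C2=C3, oxygen on C8) and sent back to C3=C8 in the step that makes the C2–chain bond.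

## Retrosynthesis

**Ether and hydroxyl (16 ⇐ 15 ⇐ 13 + 14).** The O7–C7 bond is cut last, giving commercial isofraxidin 14 and the neopentyl alcohol 13, whose chain hydroxyl is carried as the silyl ether that arrives with the chain. Cutting here rather than building the coumarin on a preformed aryl ether saves the whole heterocycle synthesis. The forward reaction is a dehydrative etherification that must tolerate a neopentyl carbon; nothing stereochemical is asked of it.

**Chain, alkene and C2 in one cut (13 ⇐ 12 ⇐ 9 + 11, 11 from 10).** The C2–chain bond is cut with allylic transposition: the three-carbon chain becomes Grignard reagent 11 (from bromide 10), and the ring becomes the tertiary allylic picolinate 9, with a C2=C3 ring alkene and the oxygen on C8. The neighbouring cut, adding the chain to the pulegone carbonyl and replacing the oxygen by hydrogen, would need hydrogen to enter C2 syn to the axial C7 group (the hindered face) and passes through an allyl ion with two tertiary termini. The chosen cut brings carbon to the open face and has only one substitutable terminus. Precursor 9 has one stereocentre fewer, no side chain, and a robust trisubstituted ring alkene in place of the sensitive exocyclic one. The forward reaction must be γ-selective and must add anti to the pseudoaxial C7 group.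

**Parking the double bond (9 ⇐ 8 ⇐ 6).** Picolinate 9 is the ester of alcohol 8, which is the Wharton transposition product of α,β-epoxy ketone 6: the carbonyl carbon C2 becomes the alkene CH and the epoxide oxygen stays on C8. This is why C1 carries a benzyloxymethyl group and not an ester: a β-keto ester would condense with hydrazine to a pyrazolone. The spiro carbon C3 of 6 becomes sp2, so its configuration is irrelevant.

**Quaternary carbon (6 ⇐ 4 ⇐ 2).** C1 is built by two enolate alkylations of pulegone oxide 2, first with benzyl chloromethyl ether (giving 4), then with iodomethane. The second electrophile enters trans to the C6 methyl, so the order (oxygenated carbon first, methyl second) gives the required configuration; the reverse order would give the C1 epimer. In 2 the α' carbon C1 is the only enolisable position, since both oxirane carbons are fully substituted and the γ-deprotonation path of pulegone is gone.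

**Chiral pool (2 ⇐ 1).** Epoxy ketone 2 is the nucleophilic epoxidation product of (R)-(+)-pulegone 1, which supplies ten of the fifteen terpenoid carbons, the C6 stereocentre in the correct absolute sense, and the latent isopropylidene.

## Roads not taken

Alternative 1: the most obvious plan cuts the ether and then the C3=C8 double bond, leading to cyclohexanone A1, to be olefinated with an isopropylidene phosphorane or by a McMurry cross-coupling with acetone. The ketone is flanked by the C2 stereocentre, so the basic, hindered ylide would enolise and epimerise C2 rather than olefinate, and tetrasubstituted alkenes are the weakest case for carbonyl olefination. A1 also needs its three contiguous stereocentres built from nothing, with no absolute control, in a run-up longer than the whole chosen route. The chosen plan never makes the alkene; it only moves it.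

Alternative 2: a bond absent from the target, between the terminal carbinol carbon of the chain and C8, gives the rearranged drimane decalin A2. The forward key step would be a Grob-type fragmentation (alkoxide on the carbinol carbon, leaving group on C3) releasing the chain as an aldehyde together with the C3=C8 alkene. The leaving group would sit on a tertiary ring-fusion carbon, and the antiperiplanar alignment requires a cis ring fusion. The acid-triggered, biomimetic version is the reverse of a Prins (carbonyl-ene) ring closure and so runs uphill, with methyl shifts in competition. The decalin with its five stereocentres also costs more steps than it saves, since most of ring A is built only to be cut.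

Alternative 3: the ring bond C1–C2 is cut and the ring formed by an Ireland–Claisen ring contraction of the eight-membered allylic lactone A3. The [3,3] shift of its silyl ketene acetal would close the cyclohexane, set C1 and C2, and create the isopropylidene at once. It is the most powerful step on paper, but A3 is a medium-ring lactone closed onto a tertiary alcohol with a trisubstituted alkene of defined geometry, and the facial and enolate-geometry control of two new centres relative to C6 through a boat-like transition state is uncertain. Pulegone already contains that ring and that alkene.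

Key step: step 6

Remark: the carbocycle is numbered C1 (quaternary), C2 (chain), C3 (isopropylidene), C4, C5, C6 (methyl), with C7 = OCH2 and C8 = isopropylidene carbon. Compounds 1, 10 and 14, benzyl chloromethyl ether and picolinic acid are taken as commercial.

## Steps

Step 1
Reactants: 1 (R)-(+)-pulegone
Product: 2 (6R)-2,2,6-trimethyl-1-oxaspiro[2.5]octan-4-one
Conditions: 30 % aq. H2O2, NaOH (cat.), MeOH, 0 °C → rt
Reagents that add atoms: hydrogen peroxide, OO
Why: Weitz–Scheffer nucleophilic epoxidation of the enone (conjugate addition of HOO− at C8, then ring closure); the new spiro centre C3 forms as a mixture that does not matter because C3 becomes sp2 again in step 4, and the C6 stereocentre is untouched.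

Step 2
Reactants: 2 (6R)-2,2,6-trimethyl-1-oxaspiro[2.5]octan-4-one
Product: 4 (6R)-5-[(benzyloxy)methyl]-2,2,6-trimethyl-1-oxaspiro[2.5]octan-4-one, via lithium enolate 3 (not isolated)
Conditions: LiN(iPr)2, THF, −78 °C; BnOCH2Cl, −78 → −30 °C
Reagents that add atoms: benzyl chloromethyl ether, ClCOCc1ccccc1
Why: Kinetic enolate alkylation with a reactive α-chloro ether; C1 is the only enolisable position of 2 because both oxirane carbons are fully substituted, and the configuration formed at C1 is irrelevant since the centre is re-enolised in step 3.

Step 3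
Reactants: 4 (6R)-5-[(benzyloxy)methyl]-2,2,6-trimethyl-1-oxaspiro[2.5]octan-4-one
Product: 6 (5S,6R)-5-[(benzyloxy)methyl]-2,2,5,6-tetramethyl-1-oxaspiro[2.5]octan-4-one, via lithium enolate 5 (not isolated)
Conditions: LiN(iPr)2, THF, −78 °C; MeI, DMPU, −78 → −40 °C
Reagents that add atoms: iodomethane, CI
Why: Alkylation of a tetrasubstituted lithium enolate; A(1,2) strain between the C1 substituent and the C6 methyl places that methyl pseudoaxial, so iodomethane should enter axially from the opposite face and the new methyl ends up trans to the C6 methyl with C7 cis to it.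

Step 4
Reactants: 6 (5S,6R)-5-[(benzyloxy)methyl]-2,2,5,6-tetramethyl-1-oxaspiro[2.5]octan-4-one
Product: 8 2-{(3R,4R)-3-[(benzyloxy)methyl]-3,4-dimethylcyclohex-1-en-1-yl}propan-2-ol, via hydrazone 7 (not isolated)
Conditions: N2H4·H2O, AcOH (cat.), MeOH, 0 °C → rt
Reagents that add atoms: none
Why: Wharton transposition: hydrazone 7 opens the oxirane to a vinyl diazene that loses N2, so the carbonyl carbon C2 becomes an alkene CH and the oxygen stays on C8; both C3 epimers of 6 should converge on the single alcohol 8 because C3 becomes sp2.

Step 5
Reactants: 8 2-{(3R,4R)-3-[(benzyloxy)methyl]-3,4-dimethylcyclohex-1-en-1-yl}propan-2-ol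
Product: 9 2-{(3R,4R)-3-[(benzyloxy)methyl]-3,4-dimethylcyclohex-1-en-1-yl}propan-2-yl pyridine-2-carboxylate
Conditions: picolinic acid, DCC, DMAP, CH2Cl2, rt
Reagents that add atoms: pyridine-2-carboxylic acid, OC(=O)c1ccccn1
Why: Steglich esterification of the only hydroxyl in the molecule; the 2-pyridyl ester is chosen because chelation to magnesium turns it into a good allylic leaving group in step 6.

Step 6
Reactants: 9 2-{(3R,4R)-3-[(benzyloxy)methyl]-3,4-dimethylcyclohex-1-en-1-yl}propan-2-yl pyridine-2-carboxylate, 10 (3-bromopropoxy)(tert-butyl)dimethylsilane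
Product: 12 benzyl [(1R,2R,6R)-2-{3-[(tert-butyldimethylsilyl)oxy]propyl}-1,6-dimethyl-3-(propan-2-ylidene)cyclohexyl]methyl ether, via Grignard reagent 11 (not isolated)
Conditions: Mg, THF, rt (10 → 11); CuBr·SMe2 (30 mol %), then 9, THF, −40 → 0 °C; aq. NH4Cl
Reagents that add atoms: none
Why: Reagent 11 and CuBr·SMe2 form a magnesium organocuprate of monovalent copper that binds the C2=C3 π bond while the picolinate nitrogen and carbonyl chelate magnesium and loosen the C8–O bond; oxidative addition at C2 anti to the departing oxygen gives a σ-allyl species of trivalent copper, and reductive elimination forms the C2–chain bond as the double bond moves out to C3=C8. The closest known reaction type is the copper-catalysed anti-SN2' (γ-selective) substitution of allylic picolinates and tertiary allylic carboxylates by Grignard reagents, and attack of organocopper reagents next to a quaternary carbon is familiar from conjugate additions to 4,4-disubstituted cyclohexenones. No ring is closed. γ-Selectivity is secured by the substrate: C8 is fully substituted, so direct displacement is not available and a copper–carbon bond there would be tertiary. The one new stereocentre, C2, is controlled by the adjacent quaternary C1: in the half-chair with the C6 methyl equatorial the C7H2OBn group is pseudoaxial, and copper should enter antiperiplanar to it through a chair-like transition state, placing the chain trans to C7 and cis to the C1 methyl. That path leads directly to the chair with chain and C7 trans-diaxial, both methyls equatorial and no A(1,3) strain against the new isopropylidene, whereas the C2 epimer would need attack syn to the pseudoaxial C7 group or, in the flipped half-chair, a syn-diaxial clash with the C6 methyl. Because C8 carries two methyls, the leaving group can take the anti position on either face and carries no stereochemical information.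

Step 7
Reactants: 12 benzyl [(1R,2R,6R)-2-{3-[(tert-butyldimethylsilyl)oxy]propyl}-1,6-dimethyl-3-(propan-2-ylidene)cyclohexyl]methyl ether
Product: 13 [(1R,2R,6R)-2-{3-[(tert-butyldimethylsilyl)oxy]propyl}-1,6-dimethyl-3-(propan-2-ylidene)cyclohexyl]methanol
Conditions: Li, NH3 (l), THF, −78 °C; NH4Cl
Reagents that add atoms: none
Why: Dissolving-metal (Birch-type) cleavage of the benzyl ether by electron transfer to the arene; the isolated tetrasubstituted alkene and the silyl ether are not reduced and no stereocentre is touched.

Step 8
Reactants: 13 [(1R,2R,6R)-2-{3-[(tert-butyldimethylsilyl)oxy]propyl}-1,6-dimethyl-3-(propan-2-ylidene)cyclohexyl]methanol, 14 isofraxidin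
Product: 15 7-{[(1R,2R,6R)-2-{3-[(tert-butyldimethylsilyl)oxy]propyl}-1,6-dimethyl-3-(propan-2-ylidene)cyclohexyl]methoxy}-6,8-dimethoxy-2H-chromen-2-one
Conditions: Bu3P=CHCN, toluene, 110 °C
Reagents that add atoms: none
Why: Mitsunobu-type dehydrative etherification with a phosphorane that tolerates the temperature needed for SN2 at a neopentyl carbon; the phenol of 14 is acidic (para to the unsaturated lactone), and C7 is not a stereocentre and has no β-hydrogen for elimination.

Step 9
Reactants: 15 7-{[(1R,2R,6R)-2-{3-[(tert-butyldimethylsilyl)oxy]propyl}-1,6-dimethyl-3-(propan-2-ylidene)cyclohexyl]methoxy}-6,8-dimethoxy-2H-chromen-2-one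
Product: 16 7-{[(1R,2R,6R)-2-(3-hydroxypropyl)-1,6-dimethyl-3-(propan-2-ylidene)cyclohexyl]methoxy}-6,8-dimethoxy-2H-chromen-2-one
Conditions: HF·pyridine, THF/pyridine, 0 °C → rt
Reagents that add atoms: none
Why: Fluoride cleavage of the primary silyl ether; the buffered reagent should leave the lactone, the aryl ether and the tetrasubstituted alkene untouched.

## Compound list

1 | (R)-(+)-pulegone, (5R)-5-methyl-2-(propan-2-ylidene)cyclohexan-1-one | C[C@@H]1CCC(=C(C)C)C(=O)C1 | starting material
2 | (6R)-2,2,6-trimethyl-1-oxaspiro[2.5]octan-4-one (pulegone oxide, both C3 epimers) | C[C@@H]1CCC2(OC2(C)C)C(=O)C1 | intermediate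
3 | lithium (6R)-2,2,6-trimethyl-1-oxaspiro[2.5]oct-4-en-4-olate | C[C@@H]1CCC2(OC2(C)C)C(O[Li])=C1 | intermediate
4 | (6R)-5-[(benzyloxy)methyl]-2,2,6-trimethyl-1-oxaspiro[2.5]octan-4-one (epimers at C3 and C5) | C[C@@H]1CCC2(OC2(C)C)C(=O)C1COCc1ccccc1 | intermediate
5 | lithium (6R)-5-[(benzyloxy)methyl]-2,2,6-trimethyl-1-oxaspiro[2.5]oct-4-en-4-olate | C[C@@H]1CCC2(OC2(C)C)C(O[Li])=C1COCc1ccccc1 | intermediate
6 | (5S,6R)-5-[(benzyloxy)methyl]-2,2,5,6-tetramethyl-1-oxaspiro[2.5]octan-4-one (both C3 epimers) | C(OCc1ccccc1)[C@]2(C)[C@H](C)CCC3(OC3(C)C)C2=O | intermediate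
7 | (5R,6R)-5-[(benzyloxy)methyl]-4-hydrazinylidene-2,2,5,6-tetramethyl-1-oxaspiro[2.5]octane | C(OCc1ccccc1)[C@]2(C)[C@H](C)CCC3(OC3(C)C)C2=NN | intermediate
8 | 2-{(3R,4R)-3-[(benzyloxy)methyl]-3,4-dimethylcyclohex-1-en-1-yl}propan-2-ol | C(OCc1ccccc1)[C@]2(C)[C@H](C)CCC(C(C)(C)O)=C2 | intermediate
9 | 2-{(3R,4R)-3-[(benzyloxy)methyl]-3,4-dimethylcyclohex-1-en-1-yl}propan-2-yl pyridine-2-carboxylate | C(OCc1ccccc1)[C@]2(C)[C@H](C)CCC(C(C)(C)OC(=O)c3ccccn3)=C2 | intermediate
10 | (3-bromopropoxy)(tert-butyl)dimethylsilane | BrCCCO[Si](C)(C)C(C)(C)C | starting material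
11 | {3-[(tert-butyldimethylsilyl)oxy]propyl}magnesium bromide | Br[Mg]CCCO[Si](C)(C)C(C)(C)C | intermediate
12 | benzyl [(1R,2R,6R)-2-{3-[(tert-butyldimethylsilyl)oxy]propyl}-1,6-dimethyl-3-(propan-2-ylidene)cyclohexyl]methyl ether | C(OCc1ccccc1)[C@]2(C)[C@H](C)CCC(=C(C)C)[C@H]2CCCO[Si](C)(C)C(C)(C)C | intermediate
13 | [(1R,2R,6R)-2-{3-[(tert-butyldimethylsilyl)oxy]propyl}-1,6-dimethyl-3-(propan-2-ylidene)cyclohexyl]methanol | OC[C@]1(C)[C@H](C)CCC(=C(C)C)[C@H]1CCCO[Si](C)(C)C(C)(C)C | intermediate
14 | isofraxidin, 7-hydroxy-6,8-dimethoxy-2H-chromen-2-one | COc1cc2ccc(=O)oc2c(OC)c1O | starting material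
15 | 7-{[(1R,2R,6R)-2-{3-[(tert-butyldimethylsilyl)oxy]propyl}-1,6-dimethyl-3-(propan-2-ylidene)cyclohexyl]methoxy}-6,8-dimethoxy-2H-chromen-2-one | COc1cc2ccc(=O)oc2c(OC)c1OC[C@]1(C)[C@H](C)CCC(=C(C)C)[C@H]1CCCO[Si](C)(C)C(C)(C)C | intermediate
16 | 7-{[(1R,2R,6R)-2-(3-hydroxypropyl)-1,6-dimethyl-3-(propan-2-ylidene)cyclohexyl]methoxy}-6,8-dimethoxy-2H-chromen-2-one | COc1cc2ccc(=O)oc2c(OC)c1OC[C@]1(C)[C@H](C)CCC(=C(C)C)[C@H]1CCCO | target

## Step count and least certain steps

Total: 9 steps. Longest linear sequence: 9 steps (1 → 16); 10 and 14 enter as commercial materials in steps 6 and 8.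

**Step 6 (key step).** The copper reagent may add too slowly at C2, which is flanked by the quaternary C1. The activated tertiary picolinate would then ionise and eliminate to the diene, or the Grignard reagent would attack the ester carbonyl and return 8. Facial selectivity could also erode if the benzyl ether oxygen directs delivery syn to C7. The fallback replaces intermolecular delivery by an intramolecular sigmatropic one, sets out from 8 and returns at 12, at the cost of four extra steps:
- Johnson–Claisen rearrangement (MeC(OEt)3, EtCO2H cat., 140 °C) should give ethyl 2-[(1R,2R,3R)-2-[(benzyloxy)methyl]-2,3-dimethyl-6-(propan-2-ylidene)cyclohexyl]acetate F1 through a [3,3] shift with the same facial preference.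
- Reduction with iBu2AlH at −78 °C would give 2-[(1R,2R,3R)-2-[(benzyloxy)methyl]-2,3-dimethyl-6-(propan-2-ylidene)cyclohexyl]acetaldehyde F2.
- Wittig methylenation (Ph3P=CH2) would give ({[(1R,2R,6R)-1,6-dimethyl-2-(prop-2-en-1-yl)-3-(propan-2-ylidene)cyclohexyl]methoxy}methyl)benzene F3.
- Hydroboration with 9-BBN and oxidation (H2O2, NaOH) would give 3-[(1R,2R,3R)-2-[(benzyloxy)methyl]-2,3-dimethyl-6-(propan-2-ylidene)cyclohexyl]propan-1-ol F4.
- Silylation (TBSCl, imidazole) would give 12.

**Step 3.** The enolate carries a benzyloxy group β to the carbanionic carbon, so loss of benzyloxide (E1cB) may compete with methylation. Deprotonation of the hindered methine may be incomplete, and the facial bias from the C6 methyl may be lower than in simple 2,3-disubstituted cyclohexanone enolates. The fallback forms the quaternary carbon from a β-dicarbonyl enolate with no β leaving group and installs the benzyl group afterwards; it sets out from 2 and returns at 6: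
- Formylation (NaH, HCO2Et) would give (6R)-5-(hydroxymethylidene)-2,2,6-trimethyl-1-oxaspiro[2.5]octan-4-one F5.
- C-Methylation (K2CO3, MeI, acetone) would give (5S,6R)-2,2,5,6-tetramethyl-4-oxo-1-oxaspiro[2.5]octane-5-carbaldehyde F6.
- Selective aldehyde reduction (NaBH4, MeOH, −78 °C) would give (5S,6R)-5-(hydroxymethyl)-2,2,5,6-tetramethyl-1-oxaspiro[2.5]octan-4-one F7.
- Benzylation under neutral conditions (2-benzyloxy-1-methylpyridinium triflate, MgO, PhCF3, 85 °C) would give 6.

**Step 4.** Hydrazone formation at a ketone flanked by a quaternary carbon and a spiro oxirane carbon may be slow, leaving time for hydrazine to open the epoxide or for cyclisation to a hydroxypyrazoline. The fallback achieves the same transposition by a radical path; it sets out from 6 and returns at 8: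
- LiAlH4 (Et2O, 0 °C) would give (5S,6R)-5-[(benzyloxy)methyl]-2,2,5,6-tetramethyl-1-oxaspiro[2.5]octan-4-ol F8.
- NaH, CS2, then MeI would give O-{(5S,6R)-5-[(benzyloxy)methyl]-2,2,5,6-tetramethyl-1-oxaspiro[2.5]octan-4-yl} S-methyl carbonodithioate F9.
- Bu3SnH and AIBN in refluxing benzene would generate the C2 radical, which opens the oxirane; the tertiary alkoxy radical then takes hydrogen from the stannane to give 8.

**Step 8.** Displacement at the neopentyl C7, next to the axial chain, may be too slow, so the activated alcohol is consumed unproductively or the C3=C8 alkene participates in ionisation. The fallback isolates a far better leaving group and uses a preformed phenoxide; it sets out from 13 and returns at 15: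
- Tf2O and 2,6-lutidine (CH2Cl2, −78 °C) would give [(1R,2R,6R)-2-{3-[(tert-butyldimethylsilyl)oxy]propyl}-1,6-dimethyl-3-(propan-2-ylidene)cyclohexyl]methyl trifluoromethanesulfonate F10.
- Displacement by the caesium phenoxide of 14 (Cs2CO3, DMF, rt → 50 °C) would give 15.

## Further compounds

F1 | step 6 | ethyl 2-[(1R,2R,3R)-2-[(benzyloxy)methyl]-2,3-dimethyl-6-(propan-2-ylidene)cyclohexyl]acetate | C(OCc1ccccc1)[C@]2(C)[C@H](C)CCC(=C(C)C)[C@H]2CC(=O)OCC
F2 | step 6 | 2-[(1R,2R,3R)-2-[(benzyloxy)methyl]-2,3-dimethyl-6-(propan-2-ylidene)cyclohexyl]acetaldehyde | C(OCc1ccccc1)[C@]2(C)[C@H](C)CCC(=C(C)C)[C@H]2CC=O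
F3 | step 6 | ({[(1R,2R,6R)-1,6-dimethyl-2-(prop-2-en-1-yl)-3-(propan-2-ylidene)cyclohexyl]methoxy}methyl)benzene | C(OCc1ccccc1)[C@]2(C)[C@H](C)CCC(=C(C)C)[C@H]2CC=C
F4 | step 6 | 3-[(1R,2R,3R)-2-[(benzyloxy)methyl]-2,3-dimethyl-6-(propan-2-ylidene)cyclohexyl]propan-1-ol | C(OCc1ccccc1)[C@]2(C)[C@H](C)CCC(=C(C)C)[C@H]2CCCO
F5 | step 3 | (6R)-5-(hydroxymethylidene)-2,2,6-trimethyl-1-oxaspiro[2.5]octan-4-one | C[C@@H]1CCC2(OC2(C)C)C(=O)C1=CO
F6 | step 3 | (5S,6R)-2,2,5,6-tetramethyl-4-oxo-1-oxaspiro[2.5]octane-5-carbaldehyde | O=C[C@]2(C)[C@H](C)CCC3(OC3(C)C)C2=O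
F7 | step 3 | (5S,6R)-5-(hydroxymethyl)-2,2,5,6-tetramethyl-1-oxaspiro[2.5]octan-4-one | OC[C@]2(C)[C@H](C)CCC3(OC3(C)C)C2=O
F8 | step 4 | (5S,6R)-5-[(benzyloxy)methyl]-2,2,5,6-tetramethyl-1-oxaspiro[2.5]octan-4-ol | C(OCc1ccccc1)[C@]2(C)[C@H](C)CCC3(OC3(C)C)C2O
F9 | step 4 | O-{(5S,6R)-5-[(benzyloxy)methyl]-2,2,5,6-tetramethyl-1-oxaspiro[2.5]octan-4-yl} S-methyl carbonodithioate | C(OCc1ccccc1)[C@]2(C)[C@H](C)CCC3(OC3(C)C)C2OC(=S)SC
F10 | step 8 | [(1R,2R,6R)-2-{3-[(tert-butyldimethylsilyl)oxy]propyl}-1,6-dimethyl-3-(propan-2-ylidene)cyclohexyl]methyl trifluoromethanesulfonate | C(OS(=O)(=O)C(F)(F)F)[C@]2(C)[C@H](C)CCC(=C(C)C)[C@H]2CCCO[Si](C)(C)C(C)(C)C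
A1 | alternative 1 | (2S,3R,4R)-3-[(benzyloxy)methyl]-2-{3-[(tert-butyldimethylsilyl)oxy]propyl}-3,4-dimethylcyclohexan-1-one | C(OCc1ccccc1)[C@]2(C)[C@H](C)CCC(=O)[C@H]2CCCO[Si](C)(C)C(C)(C)C
A2 | alternative 2 | (4aS,5R,6R)-5-[(benzyloxy)methyl]-1,1,5,6-tetramethyldecahydronaphthalene-2,8a-diol (configuration at C2 and C8a left open) | C(OCc1ccccc1)[C@]2(C)[C@H](C)CCC3(O)C(C)(C)C(O)CC[C@H]32
A3 | alternative 3 | (4R)-7-{4-[(tert-butyldimethylsilyl)oxy]butylidene}-3,4,8,8-tetramethyloxocan-2-one (C3 configuration and alkene geometry left open) | CC1C(=O)OC(C)(C)C(=CCCCO[Si](C)(C)C(C)(C)C)CC[C@H]1C
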